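## Structural features

The target is a flavanone. Ring A (a benzene ring) is fused to ring C (a dihydropyran-4-one) to give a chroman-4-one, and ring B (a second benzene ring) is attached to C2 of ring C through the single bond C2–C1'. Ring A carries hydroxyls at C5 and C7, the C5 hydroxyl being hydrogen-bonded to the C4 carbonyl. Ring B carries a methyl ether at C4' and, ortho to it at C3', a 3-methylbut-2-enyl (prenyl) chain. C2 is the only stereocentre (S), so no stereocentre stands next to another and only the absolute configuration has to be secured. C2 is fragile: it is a benzylic ether carbon β to the ketone, and base can open ring C by a retro-oxa-Michael (E1cB) pathway to an achiral 2'-hydroxychalcone, whose re-closure scrambles the centre. The trisubstituted alkene of the prenyl chain is the second weak point, being open to Markovnikov addition under protic acid and to hydrogenation. The real difficulty is to place a linear prenyl group on C3' of ring B without disturbing C2, because electrophilic prenylation of the free polyphenol would go to the far more nucleophilic C6 and C8 of ring A. The key step exploits the fact that natural (S)-hesperetin already has all three rings, the C4' methyl ether, the S configuration at C2 and an oxygen at C3', so the C3'–O bond can be converted into a triflate and exchanged for the C3'–C1'' bond.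

## Logic of the disconnections

**From 6 to 5.** Only O7 changes: the O7–H of 6 is traced back to the O7–CH2OCH3 acetal bond of 5. No skeletal bond is cut. The reason is that O7 is the most acidic phenol oxygen and must be masked while O3' is activated. Keeping the mask through the coupling gives a lipophilic, easily purified coupling product and leaves only the chelated O5–H free. The demand on the forward step is an acetal cleavage mild enough to spare the trisubstituted alkene and the C2–O1 bond.

**From 5 to 3 and 4.** The bond C3'–C1'' between ring B and the allylic CH2 is cut. It is the one skeletal bond of the target that the chiral pool does not supply, it lies far from C2, and cutting it removes the only acid-sensitive group. The gain is large: 3 contains the complete flavanone with C2 already S, and 4 is a purchasable C5 unit. The forward step must transfer the prenyl group through its CH2 terminus, must react only at the C3'–O sulfonate, and must run without base.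

**From 3 to 2.** The O3'–S bond of the sulfonate is cut, which returns an ordinary phenol. The forward step must sulfonylate the free O3'–H and leave the chelated O5–H alone. This calls for a mild triflyl donor and an amine base.

**From 2 to 1.** The O7–CH2 bond of the acetal is cut, which leads to 1. Compound 1 holds rings A, B and C, the C4' methyl ether and the S centre at C2. The forward step must alkylate O7 in preference to O3' and O5, which rests on the acidity order of the three phenols. It must use a base weak enough and a temperature low enough to keep ring C closed. Both 1 and 4 are purchased.

## Other disconnections considered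

**Alternative 1:**
- **Cut and key step.** Ring C would be cut at O1–C2 and C3–C4. This leads back to the salicylaldehyde acetal 2-(dimethoxymethyl)-3,5-bis(triisopropylsilyloxy)phenol A2 and the ring B styrene 4-ethenyl-1-methoxy-2-(3-methylbut-2-enyl)benzene A3. A chiral BINOL-derived N-triflyl phosphoramide would expel methanol from A2 to give the alkoxy ortho-quinone methide 6-(methoxymethylidene)-3,5-bis(triisopropylsilyloxy)cyclohexa-2,4-dien-1-one A4, bound to the chiral counter-anion. A4 would add across the vinyl group of A3 in an inverse-electron-demand [4+2] cycloaddition to give the 4-methoxychromane (2S,4S)-4-methoxy-2-[4-methoxy-3-(3-methylbut-2-enyl)phenyl]-5,7-bis(triisopropylsilyloxy)chromane A1.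
- **In its favour.** The step is convergent. It forms two bonds, ring C and the C2 centre from achiral parts in one catalytic operation. Either enantiomer and many ring B analogues would be reachable by changing the catalyst or the styrene. On these points it is better than the chosen plan, which is tied to one natural enantiomer and to the optical purity of the purchased flavanone.
- **Against it here.** A strong Brønsted acid would meet the acid-sensitive prenyl alkene and a very electron-rich para-alkoxystyrene that is prone to cationic oligomerisation. The prenyl alkene is itself an electron-rich 2π partner for A4, so chemoselectivity is in doubt. The enantiomeric purity would depend on the catalyst, whereas the chosen plan carries C2 unchanged. A1 has C4 at the alcohol oxidation level, so the C4 methyl ether would have to be hydrolysed, C4 oxidised to the ketone (erasing the C4 stereocentre just made) and both silyl ethers removed. The ionisable C4 position could also eliminate towards a flavene.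
- **Comparison.** A3 already contains the C3'–prenyl bond, so the aryl–prenyl coupling is not avoided. It is only moved to an earlier, achiral arene. This is equal to or slightly better than the chosen plan in that no stereocentre is present during that coupling. In step economy the alternative is clearly worse: an estimated ten or more operations against four.

**Alternative 2:**
- **Cut and key step.** The C3=C4 bond would be cut at the enol ether oxidation level. This leads back to the diene tert-butyl-[1-[2-[(1S)-1-[4-methoxy-3-(3-methylbut-2-enyl)phenyl]prop-2-enoxy]-4,6-bis(methoxymethoxy)phenyl]ethenoxy]dimethylsilane A6. The second-generation Grubbs catalyst (H2IMes)(PCy3)Cl2Ru=CHPh would load onto the monosubstituted vinyl group at C2 and close the six-membered ring C onto the silyl enol ether carbon by ring-closing metathesis. The product would be (2S)-4-(tert-butyldimethylsilyloxy)-2-[4-methoxy-3-(3-methylbut-2-enyl)phenyl]-5,7-bis(methoxymethoxy)-2H-chromene A5.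
- **In its favour.** The ring closure is neutral. C2 would be set beforehand in an allylic aryl ether that cannot enolise. A5 is already at the correct oxidation level at C4, which is better than Alternative 1. Cleavage of the silyl enol ether and of the two acetals, possibly in a single acidic operation, would lead to 6, so the end-game is about equal to that of the chosen plan.
- **Against it here.** The prenyl alkene of A6 is a second metathesis site, and cross-metathesis there would truncate the side chain. Enol ethers react sluggishly in metathesis and usually need heat. A6 is an aryl allyl ether that is both allylic and benzylic at C2, so heating invites aromatic Claisen rearrangement to C8 or ionisation. The 2-aryl-2H-chromene A5 can undergo reversible 6π electrocyclic ring opening, which would scramble C2. Setting C2 in A6 would need an enantioselective allylic etherification of a hindered, chelated ortho-acyl phenol.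
- **Comparison.** Mechanistically the alternative avoids base at the ring-forming stage, as the chosen plan does at its key step. It adds three selectivity problems that the chosen plan does not have: alkene chemoselectivity, Claisen rearrangement and chromene ring opening. It also needs an estimated ten or more operations.

**Alternative 3:**
- **Cut and key step.** Ring C would be cut at O1–C8a and C4–C4a. This leads back to the β-hydroxy ester methyl (3S)-3-hydroxy-3-[4-methoxy-3-(3-methylbut-2-enyl)phenyl]propanoate A8 and the aryne precursor 3,5-bis(methoxymethoxy)-2-(trimethylsilyl)phenyl trifluoromethanesulfonate A9. CsF would release the aryne 3,5-bis(methoxymethoxy)benzyne A10. The preformed potassium alkoxide of A8 would add to A10 to form O1–C8a, and the resulting aryl anion would attack the ester to form C4–C4a. The product would be (2S)-5,7-bis(methoxymethoxy)-4'-methoxy-3'-prenylflavanone A7.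
- **In its favour.** Two bonds and ring C would form in one convergent step. The alkoxy group next to the aryne bond of A10 directs the nucleophile to the distal carbon and places the anion beside the oxygen, which matches the 5,7-dioxygenation pattern. The carbinol centre of A8 could come from a well-established enantioselective carbonyl reduction or acetate aldol addition, in either enantiomeric series. A7 would need only acetal cleavage to reach 6, which is equal to the chosen end-game.
- **Against it here.** The alkoxide of a β-aryl-β-hydroxy ester is prone to retro-aldol cleavage and to E1cB dehydration. The aryl anion could be quenched by the acidic α-CH2 of the ester instead of acylating. The flavanone A7 would be formed in a basic fluoride medium, where the retro-oxa-Michael opening of ring C, the main fragility of this target, could erode the configuration at C2. A9 and A8 each need a multi-step preparation, and A8 again requires an earlier aryl–prenyl coupling.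
- **Comparison.** The alternative is better in flexibility and in independence from a natural source. It is equal in the final deprotection. It is worse in step count (an estimated nine to eleven operations) and in the exposure of C2 to base, which the chosen plan avoids entirely.

Key step: step 3

Assumption: purchased (2S)-hesperetin 1 is taken to be enantiomerically pure; since flavanones of natural origin can be partly racemised at C2, its purity should be confirmed by chiral HPLC and, if needed, raised by preparative chromatography on a chiral phase before step 1.

## Route

Step 1
Reactants: 1 (2S)-hesperetin [(2S)-5,7-dihydroxy-2-(3-hydroxy-4-methoxyphenyl)chroman-4-one]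
Product: 2 (2S)-7-O-(methoxymethyl)hesperetin [(2S)-5-hydroxy-2-(3-hydroxy-4-methoxyphenyl)-7-(methoxymethoxy)chroman-4-one]
Conditions: MOMCl (1.05 equiv), iPr2NEt (1.2 equiv), THF, −10 to 0 °C
Reagents that add atoms: chloromethyl methyl ether (MOMCl), COCCl
Why: Williamson-type O-alkylation of a phenoxide with an α-chloro ether: the C7 hydroxyl, para to the C4 carbonyl, is the most acidic phenol and is the one ionised by a slight excess of amine, while the C3' hydroxyl is an ordinary phenol and the C5 hydroxyl is held in its hydrogen bond to C4=O. A tertiary amine at low temperature should keep ring C closed, and because the C3' oxygen is meta to C1' it cannot open the C2–O1 bond through a quinone methide.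

Step 2
Reactants: 2 (2S)-7-O-(methoxymethyl)hesperetin
Product: 3 (2S)-7-O-(methoxymethyl)hesperetin 3'-trifluoromethanesulfonate [5-[(2S)-5-hydroxy-7-(methoxymethoxy)-4-oxochroman-2-yl]-2-methoxyphenyl trifluoromethanesulfonate]
Conditions: PhNTf2 (1.1 equiv), Et3N (1.5 equiv), DMAP (0.1 equiv), CH2Cl2, 0 °C to rt
Reagents that add atoms: N-phenylbis(trifluoromethanesulfonimide) (PhNTf2), O=S(=O)(N(c1ccccc1)S(=O)(=O)C(F)(F)F)C(F)(F)F
Why: Phenol O-triflation with an N-aryl triflimide: this mild triflyl donor reacts only with a phenoxide, which the amine generates at the free C3' hydroxyl, whereas the C5 hydroxyl is less acidic and shielded by its hydrogen bond to the C4 carbonyl and should stay free with a small excess of reagent. C2 takes no part.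

Step 3
Reactants: 3 (2S)-7-O-(methoxymethyl)hesperetin 3'-trifluoromethanesulfonate, 4 tributyl(3-methylbut-2-enyl)stannane
Product: 5 (2S)-7-O-(methoxymethyl)-4'-O-methyllicoflavanone [(2S)-5-hydroxy-2-[4-methoxy-3-(3-methylbut-2-enyl)phenyl]-7-(methoxymethoxy)chroman-4-one]
Conditions: Pd(PPh3)4 (5 mol %), LiCl (3 equiv), 4 (1.5 equiv), BHT (trace), degassed DMF, 90 °C; aq. KF work-up
Reagents that add atoms: none
Why: Stille cross-coupling of an aryl triflate with an allylic stannane. Zerovalent palladium inserts into the C3'–O bond of the triflate, the only bond in 3 that is activated for oxidative addition, and chloride from LiCl replaces the non-coordinating triflate to give the neutral complex ArPd(PPh3)2Cl, which is stable enough to wait for the stannane. Transmetalation from tin then transfers the prenyl group, and reductive elimination forms the C3'–C1'' bond and returns zerovalent palladium. No ring is closed and no stereocentre is created; C2 is a spectator and is protected by the absence of base, since the retro-oxa-Michael opening of ring C needs an enolate. The selectivity that matters is linear against branched transfer: whichever allyl terminus first reaches palladium, the allyl ligand equilibrates through its eta-3 form, and bond formation should occur at the unsubstituted CH2 terminus because coupling at the dimethyl-bearing carbon would build a quaternary benzylic centre next to the ortho methoxy group. The closest known reaction type is the LiCl-promoted coupling of aryl triflates with allyl- and prenyltributylstannanes. The chelated C5 hydroxyl, the acetal and the ketone are inert under these neutral conditions, and aqueous KF removes the tin residues as insoluble Bu3SnF.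

Step 4
Reactants: 5 (2S)-7-O-(methoxymethyl)-4'-O-methyllicoflavanone
Product: 6 4'-O-methyllicoflavanone [(2S)-5,7-dihydroxy-2-[4-methoxy-3-(3-methylbut-2-enyl)phenyl]chroman-4-one]
Conditions: 3 M aq. HCl (excess), MeOH, rt to 40 °C
Reagents that add atoms: none
Why: Acid-catalysed cleavage of a methoxymethyl ether (acetal solvolysis): protonation and loss of the oxocarbenium ion, which methanol traps, frees the C7 phenol, and this acetal is especially labile because the phenol para to the carbonyl is a good leaving group. Dilute acid at low temperature should leave the trisubstituted alkene, which has no neighbouring free hydroxyl to cyclise onto, and the configuration at C2 unchanged.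

## Compound list

1 | (2S)-hesperetin, (2S)-5,7-dihydroxy-2-(3-hydroxy-4-methoxyphenyl)chroman-4-one | COc1ccc([C@@H]2CC(=O)c3c(O)cc(O)cc3O2)cc1O | starting material
2 | (2S)-7-O-(methoxymethyl)hesperetin, (2S)-5-hydroxy-2-(3-hydroxy-4-methoxyphenyl)-7-(methoxymethoxy)chroman-4-one | COc1ccc([C@@H]2CC(=O)c3c(O)cc(OCOC)cc3O2)cc1O | intermediate
3 | (2S)-7-O-(methoxymethyl)hesperetin 3'-trifluoromethanesulfonate, 5-[(2S)-5-hydroxy-7-(methoxymethoxy)-4-oxochroman-2-yl]-2-methoxyphenyl trifluoromethanesulfonate | COc1ccc([C@@H]2CC(=O)c3c(O)cc(OCOC)cc3O2)cc1OS(=O)(=O)C(F)(F)F | intermediate
4 | tributyl(3-methylbut-2-enyl)stannane | CC(C)=CC[Sn](CCCC)(CCCC)CCCC | starting material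
5 | (2S)-7-O-(methoxymethyl)-4'-O-methyllicoflavanone, (2S)-5-hydroxy-2-[4-methoxy-3-(3-methylbut-2-enyl)phenyl]-7-(methoxymethoxy)chroman-4-one | COc1ccc([C@@H]2CC(=O)c3c(O)cc(OCOC)cc3O2)cc1CC=C(C)C | intermediate
6 | 4'-O-methyllicoflavanone, (2S)-5,7-dihydroxy-2-[4-methoxy-3-(3-methylbut-2-enyl)phenyl]chroman-4-one | COc1ccc([C@@H]2CC(=O)c3c(O)cc(O)cc3O2)cc1CC=C(C)C | target

## Step count and least certain steps

Total step count: 4. Longest linear sequence: 4 steps (1 to 2 to 3 to 5 to 6); 4 enters at step 3.

**Step 3 (key step).**
- What may go wrong: transfer of the prenyl group through its substituted terminus, or migration of the double bond into conjugation with ring B by β-hydride elimination and re-insertion at palladium. Oxidative addition into an electron-rich aryl triflate with an ortho methoxy group may also be slow, which would let sulfur–oxygen cleavage back to the phenol or simple reduction of the triflate compete.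
- Fallback: the prenyl group is built in two stages so that the regiochemical question does not arise. From 3, the same Pd(PPh3)4 and LiCl conditions with allyltributylstannane should give the allyl arene (2S)-5-hydroxy-2-[4-methoxy-3-(prop-2-enyl)phenyl]-7-(methoxymethoxy)chroman-4-one F1, because an unsubstituted allyl group gives the same product from either terminus. Olefin cross-metathesis of F1 with a large excess of 2-methylbut-2-ene and the second-generation Grubbs catalyst (H2IMes)(PCy3)Cl2Ru=CHPh in CH2Cl2 at rt to 40 °C should then install the two methyl groups. The sequence returns to the route at 5.

**Step 1.**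
- What may go wrong: incomplete discrimination between the C7 and C3' hydroxyls, leading to alkylation at the wrong oxygen or at both. Partial loss of optical purity by amine-induced reversible opening of ring C is a second concern.
- Fallback: the differentiation is based on selective acyl removal instead of selective alkylation. From 1, Ac2O in pyridine should give (2S)-hesperetin 3',5,7-triacetate F2. Thiophenol with catalytic imidazole in NMP should then remove only the most activated ester, at C7, to give (2S)-3',5-di-O-acetylhesperetin F3. The single free phenol of F3 is alkylated with MOMCl and iPr2NEt to give (2S)-3',5-di-O-acetyl-7-O-(methoxymethyl)hesperetin F4. Cold methanolic NH3 (0 °C, short contact) should cleave both acetates and return to the route at 2.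

**Step 4.**
- What may go wrong: acid-promoted Markovnikov addition of methanol, water or chloride to the prenyl double bond, or slow acid-catalysed opening and re-closure of ring C with erosion of configuration.
- Fallback: the order of events is changed so that acid never meets the alkene. From 3, the same HCl in MeOH treatment (the aryl triflate is stable to it) should give (2S)-hesperetin 3'-trifluoromethanesulfonate F5. The neutral Stille coupling of F5 with 4 (Pd(PPh3)4, LiCl, DMF, 90 °C) should then deliver the prenyl group directly and return to the route at 6. A larger excess of 4 is used because the acidic C7 phenol can slowly protonate the allylic stannane.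

In all cases the optical purity at C2 should be followed by chiral HPLC at 2, 3, 5 and 6.

## Further compounds

F1 | step 3 | (2S)-5-hydroxy-2-[4-methoxy-3-(prop-2-enyl)phenyl]-7-(methoxymethoxy)chroman-4-one | COc1ccc([C@@H]2CC(=O)c3c(O)cc(OCOC)cc3O2)cc1CC=C
F2 | step 1 | (2S)-hesperetin 3',5,7-triacetate | COc1ccc([C@@H]2CC(=O)c3c(OC(C)=O)cc(OC(C)=O)cc3O2)cc1OC(C)=O
F3 | step 1 | (2S)-3',5-di-O-acetylhesperetin | COc1ccc([C@@H]2CC(=O)c3c(OC(C)=O)cc(O)cc3O2)cc1OC(C)=O
F4 | step 1 | (2S)-3',5-di-O-acetyl-7-O-(methoxymethyl)hesperetin | COc1ccc([C@@H]2CC(=O)c3c(OC(C)=O)cc(OCOC)cc3O2)cc1OC(C)=O
F5 | step 4 | (2S)-hesperetin 3'-trifluoromethanesulfonate | COc1ccc([C@@H]2CC(=O)c3c(O)cc(O)cc3O2)cc1OS(=O)(=O)C(F)(F)F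
A1 | alternative 1 | (2S,4S)-4-methoxy-2-[4-methoxy-3-(3-methylbut-2-enyl)phenyl]-5,7-bis(triisopropylsilyloxy)chromane | COc1ccc([C@@H]2C[C@H](OC)c3c(O[Si](C(C)C)(C(C)C)C(C)C)cc(O[Si](C(C)C)(C(C)C)C(C)C)cc3O2)cc1CC=C(C)C
A2 | alternative 1 | 2-(dimethoxymethyl)-3,5-bis(triisopropylsilyloxy)phenol | COC(OC)c1c(O)cc(O[Si](C(C)C)(C(C)C)C(C)C)cc1O[Si](C(C)C)(C(C)C)C(C)C
A3 | alternative 1 | 4-ethenyl-1-methoxy-2-(3-methylbut-2-enyl)benzene | COc1ccc(C=C)cc1CC=C(C)C
A4 | alternative 1 | 6-(methoxymethylidene)-3,5-bis(triisopropylsilyloxy)cyclohexa-2,4-dien-1-one | COC=C1C(=O)C=C(O[Si](C(C)C)(C(C)C)C(C)C)C=C1O[Si](C(C)C)(C(C)C)C(C)C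
A5 | alternative 2 | (2S)-4-(tert-butyldimethylsilyloxy)-2-[4-methoxy-3-(3-methylbut-2-enyl)phenyl]-5,7-bis(methoxymethoxy)-2H-chromene | COc1ccc([C@@H]2C=C(O[Si](C)(C)C(C)(C)C)c3c(OCOC)cc(OCOC)cc3O2)cc1CC=C(C)C
A6 | alternative 2 | tert-butyl-[1-[2-[(1S)-1-[4-methoxy-3-(3-methylbut-2-enyl)phenyl]prop-2-enoxy]-4,6-bis(methoxymethoxy)phenyl]ethenoxy]dimethylsilane | COc1ccc([C@H](C=C)Oc2cc(OCOC)cc(OCOC)c2C(=C)O[Si](C)(C)C(C)(C)C)cc1CC=C(C)C
A7 | alternative 3 | (2S)-5,7-bis(methoxymethoxy)-4'-methoxy-3'-prenylflavanone | COc1ccc([C@@H]2CC(=O)c3c(OCOC)cc(OCOC)cc3O2)cc1CC=C(C)C
A8 | alternative 3 | methyl (3S)-3-hydroxy-3-[4-methoxy-3-(3-methylbut-2-enyl)phenyl]propanoate | COC(=O)C[C@H](O)c1ccc(OC)c(CC=C(C)C)c1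
A9 | alternative 3 | 3,5-bis(methoxymethoxy)-2-(trimethylsilyl)phenyl trifluoromethanesulfonate | COCOc1cc(OCOC)c([Si](C)(C)C)c(OS(=O)(=O)C(F)(F)F)c1
A10 | alternative 3 | 3,5-bis(methoxymethoxy)benzyne | COCOC1=CC(OCOC)=CC#C1
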